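The cyclopentane is made from a four-membered ketone. Ring carbons C1, C3, C4 and C5 are assembled first by [2+2] addition of dichloroketene to an (E)-propenyl ether that carries a chiral 1-arylethyl group on oxygen. The lone methylene C2, flanked by the quaternary C1 and the methyl-bearing C3, is then inserted. In one operation diazomethane converts the trans-2,2-dichloro-3-alkoxy-4-methylcyclobutanone into the cyclopentanone, forming the C1–C2 and C2–C3 bonds, keeping the trans C3/C4 pair and leaving a CCl2 handle at C5 for the enal arm. The C1 side chain follows by carbonyl addition, crotylboration and cross-metathesis.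

Key step: step 5

Locants: the ring is numbered as in the target, C1 (quaternary, O-bearing), C2 (CH2), C3 (CHCH3), C4 (CH–O), C5 (CH with the arm); the C1 side chain is C1'–C7' outward. Compounds 11–21 carry systematic cycloalkanone names; from 25 on the target locants are used. In the target C1–O, C4–O and the C5 arm lie on one ring face, C1' and the C3 methyl on the other.

Assumption: the (S)-configured auxiliary, reacting through the s-trans enol ether with its carbinol C–H in the alkene plane, should expose the alkene face that leads to (3S,4S)-11; if the opposite face reacted, the (R)-alcohol would be used and nothing else would change.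

Stereochemical check: the methyl- and oxygen-bearing carbons of 11 and 15 correspond to C3 (R) and C4 (S) of the target; the target descriptors in the locants used here are C1 R, C3 R, C4 S, C5 S, C1' R, C2' R.

Step 1
Reactants: 1 (S)-1-(2,4,6-triisopropylphenyl)ethanol; 2 trichloroethylene
Product: 7 prop-1-yn-1-yl (S)-1-(2,4,6-triisopropylphenyl)ethyl ether, via dichloroacetylene 3 (not isolated), via 1,2-dichlorovinyl ether 4 (not isolated), via chloroethynyl ether 5 (not isolated), via lithium alkynyl ether 6 (not isolated)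
Conditions: KH, THF, 0 °C to rt; 2, −50 °C to rt; n-BuLi (2.4 equiv), −78 to −40 °C; MeI, DMPU, −78 °C to rt
Reagents that add atoms: iodomethane, CI
Why: One-pot ynol ether synthesis in which the potassium alkoxide adds to dichloroacetylene formed by dehydrochlorination of 2, n-BuLi then effects elimination and chlorine–lithium exchange, and the lithium alkynyl ether is C-methylated (addition–elimination then alkylation), the carbinol stereocenter being untouched.

Step 2
Reactants: 7 prop-1-yn-1-yl (S)-1-(2,4,6-triisopropylphenyl)ethyl ether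
Product: 8 (E)-prop-1-en-1-yl (S)-1-(2,4,6-triisopropylphenyl)ethyl ether
Conditions: LiAlH4, THF, reflux; then H2O, aq. NaOH
Reagents that add atoms: none
Why: Trans-selective hydroalumination of the electron-rich alkyne by LiAlH4 followed by protonolysis should give the (E)-enol ether (alkyne to trans-alkene reduction).

Step 3
Reactants: 8 (E)-prop-1-en-1-yl (S)-1-(2,4,6-triisopropylphenyl)ethyl ether; 9 trichloroacetyl chloride
Product: 11 (3S,4S)-2,2-dichloro-4-methyl-3-[(1S)-1-(2,4,6-triisopropylphenyl)ethoxy]cyclobutan-1-one, via dichloroketene 10 (not isolated)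
Conditions: Zn–Cu couple, Et2O, slow addition of 9, 0 °C to rt
Reagents that add atoms: none
Why: Thermal ketene–alkene [2+2] cycloaddition in which dichloroketene bonds through its carbonyl carbon to the nucleophilic β-carbon of the enol ether, the E geometry is transferred suprafacially to the trans methyl/alkoxy pair and the triisopropylphenyl group shields one alkene face, so that both new stereocenters (future C3 and C4) arise under auxiliary control, any minor diastereomer being removed by crystallization or chromatography.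

Step 4
Reactants: 12 N-methyl-N-nitroso-4-methylbenzenesulfonamide
Product: 13 diazomethane (dilute ethereal solution, used at once)
Conditions: KOH, H2O/EtOH/Et2O, 65 °C, co-distillation with Et2O, flame-polished glassware, blast shield
Reagents that add atoms: none
Why: Base-induced fragmentation of the N-methyl-N-nitrososulfonamide releases diazomethane, which co-distils with ether (standard diazomethane generation).

Step 5
Reactants: 11 (3S,4S)-2,2-dichloro-4-methyl-3-[(1S)-1-(2,4,6-triisopropylphenyl)ethoxy]cyclobutan-1-one; 13 diazomethane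
Product: 15 (3S,4R)-2,2-dichloro-4-methyl-3-[(1S)-1-(2,4,6-triisopropylphenyl)ethoxy]cyclopentan-1-one, via diazonium betaine 14 (not isolated)
Conditions: 13 (about 3 equiv) in Et2O, MeOH (few %), 0 °C to rt
Reagents that add atoms: none
Why: Diazomethane adds through carbon to the strained, chlorine-activated carbonyl of 11 to give betaine 14, and the non-halogenated α-carbon (future C3) then shifts from the carbonyl carbon to the diazonium-bearing CH2 as N2 leaves, which creates the C1–C2 and C2–C3 bonds. The closest known reaction type is the diazoalkane homologation of ketones (Büchner–Curtius–Schlotterbeck ring enlargement), which is established for α,α-dichlorocyclobutanones from ketene cycloadditions. The five-membered ring is closed by a 1,2-alkyl shift that enlarges the four-membered ring by one carbon, not by an end-to-end cyclization. No stereocenter is created, because the migrating carbon keeps its configuration and C4 is a spectator, so the trans C3/C4 relation of step 3 is carried over. The step needs migration of C3 in preference to the CCl2 carbon, secured by the poor migratory aptitude of the electron-poor dichlorinated carbon, and it needs to stop after one insertion, secured by the loss of ring strain and the lower electrophilicity of the cyclopentanone.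

Step 6
Reactants: 15 (3S,4R)-2,2-dichloro-4-methyl-3-[(1S)-1-(2,4,6-triisopropylphenyl)ethoxy]cyclopentan-1-one; 16 methacrolein
Product: 18 (3S,4R)-2-chloro-2-(1-hydroxy-2-methylprop-2-en-1-yl)-4-methyl-3-[(1S)-1-(2,4,6-triisopropylphenyl)ethoxy]cyclopentan-1-one (isomers at C2 and at the carbinol carbon), via lithium chloro-enolate 17 (not isolated)
Conditions: MeLi (2 equiv), CuI, Et2O/THF, −78 °C; 15, −78 °C; 16 (3 equiv), −78 °C; sat. aq. NH4Cl, −78 °C
Reagents that add atoms: none
Why: Halogen–metal exchange of one chlorine by the cuprate gives the C5 chloro-enolate regiospecifically (reductive enolate formation from an α,α-dihalo ketone), and this is trapped at −78 °C by 1,2-aldol addition to methacrolein before loss of the β-alkoxide can compete, the configurations at C5 and at the carbinol carbon being immaterial because both are reset in steps 7 and 8.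

Step 7
Reactants: 18 (3S,4R)-2-chloro-2-(1-hydroxy-2-methylprop-2-en-1-yl)-4-methyl-3-[(1S)-1-(2,4,6-triisopropylphenyl)ethoxy]cyclopentan-1-one
Product: 19 (2S,3S,4R)-2-(1-hydroxy-2-methylprop-2-en-1-yl)-4-methyl-3-[(1S)-1-(2,4,6-triisopropylphenyl)ethoxy]cyclopentan-1-one (carbinol epimers)
Conditions: Bu3SnH, AIBN (cat.), toluene, 80 °C
Reagents that add atoms: none
Why: Radical chain dechlorination of the α-chloro ketone, in which the planar α-keto radical at C5 should take hydrogen from Bu3SnH on the face opposite the bulky C4 ether and so place the C5 arm cis to the C4 oxygen as in the target.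

Step 8
Reactants: 19 (2S,3S,4R)-2-(1-hydroxy-2-methylprop-2-en-1-yl)-4-methyl-3-[(1S)-1-(2,4,6-triisopropylphenyl)ethoxy]cyclopentan-1-one
Product: 21 (2S,3S,4R)-2-[(E)-3-(tert-butyldimethylsilyloxy)-2-methylprop-1-en-1-yl]-4-methyl-3-[(1S)-1-(2,4,6-triisopropylphenyl)ethoxy]cyclopentan-1-one, via primary allylic alcohol 20 (not isolated)
Conditions: Ph3SiOReO3 (5 mol %), Et2O, −50 to 0 °C; then TBSCl, imidazole, CH2Cl2, 0 °C
Reagents that add atoms: tert-butyldimethylsilyl chloride, CC(C)(C)[Si](C)(C)Cl
Why: Rhenium-oxo-catalysed 1,3-transposition of the allylic alcohol ([3,3] shift of the allyl perrhenate) runs downhill from the secondary alcohol with a 1,1-disubstituted alkene to the primary alcohol with the trisubstituted (E)-alkene, and immediate mild silylation of 20 fixes it without disturbing the C5 stereocenter.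

Step 9
Reactants: 21 (2S,3S,4R)-2-[(E)-3-(tert-butyldimethylsilyloxy)-2-methylprop-1-en-1-yl]-4-methyl-3-[(1S)-1-(2,4,6-triisopropylphenyl)ethoxy]cyclopentan-1-one; 22 1,3-dithiane
Product: 26 1-(1,3-dithian-2-yl)-3-methyl-4-[(1S)-1-(2,4,6-triisopropylphenyl)ethoxy]-5-[(E)-3-(tert-butyldimethylsilyloxy)-2-methylprop-1-enyl]cyclopentyl acetate (C1–OAc cis to C4–O and to the C5 arm), via 2-lithio-1,3-dithiane 23 (not isolated), via dithianylcerium dichloride 24 (not isolated), via cerium alkoxide 25 (not isolated)
Conditions: 22, n-BuLi, THF, −30 °C; anhydrous CeCl3, −78 °C; 21, −78 °C; Ac2O, DMAP, −78 °C to rt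
Reagents that add atoms: acetic anhydride, CC(=O)OC(C)=O
Why: Organocerium 1,2-addition of the dithiane anion as formyl anion equivalent, whose low basicity spares the enolizable β,γ-unsaturated ketone, should occur on the ring face opposite the C5 arm and the C4 ether and so set C1 with its oxygen cis to both, and the hindered tertiary alkoxide is acetylated in the same flask (alkoxide trapping by Ac2O).

Step 10
Reactants: 26 1-(1,3-dithian-2-yl)-3-methyl-4-[(1S)-1-(2,4,6-triisopropylphenyl)ethoxy]-5-[(E)-3-(tert-butyldimethylsilyloxy)-2-methylprop-1-enyl]cyclopentyl acetate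
Product: 27 1-acetoxy-3-methyl-4-[(1S)-1-(2,4,6-triisopropylphenyl)ethoxy]-5-[(E)-3-(tert-butyldimethylsilyloxy)-2-methylprop-1-enyl]cyclopentane-1-carbaldehyde
Conditions: MeI, CaCO3, MeCN/H2O, 40 °C
Reagents that add atoms: water, O
Why: S-Alkylative hydrolysis of the dithioacetal, buffered by CaCO3, unmasks the non-enolizable α-acetoxy aldehyde under neutral conditions that spare the silyl ether, the acetate and the alkene.

Step 11
Reactants: 27 1-acetoxy-3-methyl-4-[(1S)-1-(2,4,6-triisopropylphenyl)ethoxy]-5-[(E)-3-(tert-butyldimethylsilyloxy)-2-methylprop-1-enyl]cyclopentane-1-carbaldehyde; 28 (E)-but-2-ene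
Product: 31 1-[(1R,2R)-1-hydroxy-2-methylbut-3-enyl]-3-methyl-4-[(1S)-1-(2,4,6-triisopropylphenyl)ethoxy]-5-[(E)-3-(tert-butyldimethylsilyloxy)-2-methylprop-1-enyl]cyclopentyl acetate, via crotylpotassium 29 (not isolated), via crotyldiisopinocampheylborane 30 (not isolated)
Conditions: 28, KOtBu, n-BuLi, THF, −78 to −45 °C; (+)-Ipc2BOMe, −78 °C; BF3·OEt2; 27, −78 °C; then 8-hydroxyquinoline, MeOH, rt
Reagents that add atoms: none
Why: Brown crotylboration through a chair Zimmerman–Traxler transition state, in which the (E)-crotyl geometry gives the 1',2'-anti relation and the isopinocampheyl groups derived from (−)-α-pinene should direct attack to the Re face of the aldehyde (reagent control), giving C1' and C2' as in the target, while the non-basic 8-hydroxyquinoline work-up avoids acetyl migration.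

Step 12
Reactants: 31 1-[(1R,2R)-1-hydroxy-2-methylbut-3-enyl]-3-methyl-4-[(1S)-1-(2,4,6-triisopropylphenyl)ethoxy]-5-[(E)-3-(tert-butyldimethylsilyloxy)-2-methylprop-1-enyl]cyclopentyl acetate
Product: 32 C1,C1'-diacetate of 31
Conditions: Ac2O, Et3N, DMAP, CH2Cl2, rt to 40 °C
Reagents that add atoms: acetic anhydride, CC(=O)OC(C)=O
Why: DMAP-catalysed acylation of the secondary alcohol (standard esterification) touches no stereocenter.

Step 13
Reactants: 33 1-bromo-3-methylbut-2-ene; 34 acetaldehyde
Product: 35 3,3-dimethylpent-4-en-2-ol (racemic)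
Conditions: Zn dust, THF/sat. aq. NH4Cl, 0 °C to rt
Reagents that add atoms: none
Why: Barbier-type zinc allylation in which the prenylzinc species reacts at its γ-carbon through a cyclic transition state gives the 2,2-dimethyl homoallylic alcohol, whose carbinol center is oxidized in the next step.

Step 14
Reactants: 35 3,3-dimethylpent-4-en-2-ol
Product: 36 3,3-dimethylpent-4-en-2-one
Conditions: (COCl)2, DMSO, CH2Cl2, −78 °C; Et3N, −78 to 0 °C
Reagents that add atoms: none
Why: Swern oxidation of the secondary alcohol gives the β,γ-unsaturated ketone, which cannot move into conjugation because its α-carbon is quaternary.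

Step 15
Reactants: 32 C1,C1'-diacetate of 31; 36 3,3-dimethylpent-4-en-2-one
Product: 37 diacetate with the complete side chain (E)-CH(OAc)CH(CH3)CH=CHC(CH3)2C(O)CH3 at C1, auxiliary ether at C4 and silyl ether on the C5 arm
Conditions: 36 (10 equiv), second-generation Hoveyda–Grubbs catalyst RuCl2(H2IMes)(=CH–C6H4–2-OiPr) (10 mol %), CH2Cl2, 40 °C
Reagents that add atoms: none
Why: Olefin cross-metathesis between the monosubstituted alkene of 32 and the vinyl group of 36 used in excess, where 36 with its quaternary allylic carbon does not homodimerize, the trisubstituted arm alkene is inert and the bulky flanking groups favor the (E)-alkene.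

Step 16
Reactants: 37 diacetate with the complete side chain, auxiliary ether at C4 and silyl ether on the C5 arm
Product: 38 C4 alcohol with the (E)-3-hydroxy-2-methylprop-1-enyl arm at C5 (C1 and C1' acetates retained)
Conditions: CF3CO2H/CH2Cl2 (1:5), H2O (few equiv), 0 °C
Reagents that add atoms: none
Why: Acidolysis of the benzylic auxiliary ether through the stabilized 1-arylethyl cation (SN1 ether cleavage) with concurrent acid hydrolysis of the primary silyl ether should leave the acetates, the ketone and all stereocenters untouched at 0 °C.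

Step 17
Reactants: 38 C4 alcohol with the (E)-3-hydroxy-2-methylprop-1-enyl arm
Product: 39 C4 alcohol with the (E)-2-methyl-3-oxoprop-1-enyl arm
Conditions: MnO2 (activated, excess), CH2Cl2, rt
Reagents that add atoms: none
Why: Chemoselective MnO2 oxidation of the primary allylic alcohol gives the (E)-enal while the saturated secondary C4 alcohol does not react.

Step 18
Reactants: 39 C4 alcohol with the (E)-2-methyl-3-oxoprop-1-enyl arm
Product: 40 target CNP0489076.2
Conditions: BzCl, pyridine, DMAP (cat.), CH2Cl2, 0 °C to rt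
Reagents that add atoms: benzoyl chloride, O=C(Cl)c1ccccc1
Why: DMAP-catalysed benzoylation of the remaining secondary alcohol proceeds with retention at C4 and completes the target.

Compound list
1 | (S)-1-(2,4,6-triisopropylphenyl)ethanol | O[C@@H](C)c1c(C(C)C)cc(C(C)C)cc1C(C)C | starting material
2 | trichloroethylene | ClC=C(Cl)Cl | starting material
3 | dichloroacetylene | ClC#CCl | intermediate
4 | (E)-1,2-dichlorovinyl (S)-1-(2,4,6-triisopropylphenyl)ethyl ether | Cl/C=C(/Cl)O[C@@H](C)c1c(C(C)C)cc(C(C)C)cc1C(C)C | intermediate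
5 | chloroethynyl (S)-1-(2,4,6-triisopropylphenyl)ethyl ether | ClC#CO[C@@H](C)c1c(C(C)C)cc(C(C)C)cc1C(C)C | intermediate
6 | {[(S)-1-(2,4,6-triisopropylphenyl)ethoxy]ethynyl}lithium | [Li]C#CO[C@@H](C)c1c(C(C)C)cc(C(C)C)cc1C(C)C | intermediate
7 | prop-1-yn-1-yl (S)-1-(2,4,6-triisopropylphenyl)ethyl ether | CC#CO[C@@H](C)c1c(C(C)C)cc(C(C)C)cc1C(C)C | intermediate
8 | (E)-prop-1-en-1-yl (S)-1-(2,4,6-triisopropylphenyl)ethyl ether | C/C=C/O[C@@H](C)c1c(C(C)C)cc(C(C)C)cc1C(C)C | intermediate
9 | trichloroacetyl chloride | ClC(=O)C(Cl)(Cl)Cl | starting material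
10 | dichloroketene | ClC(Cl)=C=O | intermediate
11 | (3S,4S)-2,2-dichloro-4-methyl-3-[(1S)-1-(2,4,6-triisopropylphenyl)ethoxy]cyclobutan-1-one | O=C1[C@@H](C)[C@H](O[C@@H](C)c2c(C(C)C)cc(C(C)C)cc2C(C)C)C1(Cl)Cl | intermediate
12 | N-methyl-N-nitroso-4-methylbenzenesulfonamide | Cc1ccc(cc1)S(=O)(=O)N(C)N=O | starting material
13 | diazomethane | C=[N+]=[N-] | intermediate
14 | diazonium betaine from addition of 13 to the carbonyl of 11 (new carbinolate center undefined) | [O-]C1(C[N+]#N)[C@@H](C)[C@H](O[C@@H](C)c2c(C(C)C)cc(C(C)C)cc2C(C)C)C1(Cl)Cl | intermediate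
15 | (3S,4R)-2,2-dichloro-4-methyl-3-[(1S)-1-(2,4,6-triisopropylphenyl)ethoxy]cyclopentan-1-one | O=C1C[C@@H](C)[C@H](O[C@@H](C)c2c(C(C)C)cc(C(C)C)cc2C(C)C)C1(Cl)Cl | intermediate
16 | methacrolein | CC(=C)C=O | starting material
17 | lithium (3S,4R)-2-chloro-4-methyl-3-[(1S)-1-(2,4,6-triisopropylphenyl)ethoxy]cyclopent-1-en-1-olate | [Li]OC1=C(Cl)[C@@H](O[C@@H](C)c2c(C(C)C)cc(C(C)C)cc2C(C)C)[C@H](C)C1 | intermediate
18 | (3S,4R)-2-chloro-2-(1-hydroxy-2-methylprop-2-en-1-yl)-4-methyl-3-[(1S)-1-(2,4,6-triisopropylphenyl)ethoxy]cyclopentan-1-one, isomers at C2 and the carbinol carbon | O=C1C[C@@H](C)[C@H](O[C@@H](C)c2c(C(C)C)cc(C(C)C)cc2C(C)C)C1(Cl)C(O)C(C)=C | intermediate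
19 | (2S,3S,4R)-2-(1-hydroxy-2-methylprop-2-en-1-yl)-4-methyl-3-[(1S)-1-(2,4,6-triisopropylphenyl)ethoxy]cyclopentan-1-one, carbinol epimers | O=C1C[C@@H](C)[C@H](O[C@@H](C)c2c(C(C)C)cc(C(C)C)cc2C(C)C)[C@@H]1C(O)C(C)=C | intermediate
20 | (2S,3S,4R)-2-[(E)-3-hydroxy-2-methylprop-1-en-1-yl]-4-methyl-3-[(1S)-1-(2,4,6-triisopropylphenyl)ethoxy]cyclopentan-1-one | O=C1C[C@@H](C)[C@H](O[C@@H](C)c2c(C(C)C)cc(C(C)C)cc2C(C)C)[C@@H]1/C=C(\C)CO | intermediate
21 | (2S,3S,4R)-2-[(E)-3-(tert-butyldimethylsilyloxy)-2-methylprop-1-en-1-yl]-4-methyl-3-[(1S)-1-(2,4,6-triisopropylphenyl)ethoxy]cyclopentan-1-one | O=C1C[C@@H](C)[C@H](O[C@@H](C)c2c(C(C)C)cc(C(C)C)cc2C(C)C)[C@@H]1/C=C(\C)CO[Si](C)(C)C(C)(C)C | intermediate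
22 | 1,3-dithiane | C1CSCSC1 | starting material
23 | 2-lithio-1,3-dithiane | [Li]C1SCCCS1 | intermediate
24 | (1,3-dithian-2-yl)cerium dichloride | Cl[Ce](Cl)C1SCCCS1 | intermediate
25 | dichlorocerium alkoxide of the C1 adduct (dithianyl on the face of the C3 methyl, O on the face of C4–O and the C5 arm) | C1CSC(SC1)[C@@]2(O[Ce](Cl)Cl)C[C@@H](C)[C@H](O[C@@H](C)c3c(C(C)C)cc(C(C)C)cc3C(C)C)[C@@H]2/C=C(\C)CO[Si](C)(C)C(C)(C)C | intermediate
26 | 1-(1,3-dithian-2-yl)-3-methyl-4-[(1S)-1-(2,4,6-triisopropylphenyl)ethoxy]-5-[(E)-3-(tert-butyldimethylsilyloxy)-2-methylprop-1-enyl]cyclopentyl acetate | C1CSC(SC1)[C@@]2(OC(C)=O)C[C@@H](C)[C@H](O[C@@H](C)c3c(C(C)C)cc(C(C)C)cc3C(C)C)[C@@H]2/C=C(\C)CO[Si](C)(C)C(C)(C)C | intermediate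
27 | 1-acetoxy-3-methyl-4-[(1S)-1-(2,4,6-triisopropylphenyl)ethoxy]-5-[(E)-3-(tert-butyldimethylsilyloxy)-2-methylprop-1-enyl]cyclopentane-1-carbaldehyde | O=C[C@@]1(OC(C)=O)C[C@@H](C)[C@H](O[C@@H](C)c2c(C(C)C)cc(C(C)C)cc2C(C)C)[C@@H]1/C=C(\C)CO[Si](C)(C)C(C)(C)C | intermediate
28 | (E)-but-2-ene | C/C=C/C | starting material
29 | (E)-but-2-enylpotassium | [K+].[CH2-]/C=C/C | intermediate
30 | B-[(E)-but-2-enyl]diisopinocampheylborane, isopinocampheyl groups from (−)-α-pinene | C/C=C/CB([C@H]1C[C@H]2C[C@@H]([C@@H]1C)C2(C)C)[C@H]1C[C@H]2C[C@@H]([C@@H]1C)C2(C)C | intermediate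
31 | 1-[(1R,2R)-1-hydroxy-2-methylbut-3-enyl]-3-methyl-4-[(1S)-1-(2,4,6-triisopropylphenyl)ethoxy]-5-[(E)-3-(tert-butyldimethylsilyloxy)-2-methylprop-1-enyl]cyclopentyl acetate | O[C@H]([C@H](C)C=C)[C@@]1(OC(C)=O)C[C@@H](C)[C@H](O[C@@H](C)c2c(C(C)C)cc(C(C)C)cc2C(C)C)[C@@H]1/C=C(\C)CO[Si](C)(C)C(C)(C)C | intermediate
32 | C1,C1'-diacetate of 31 | CC(=O)O[C@H]([C@H](C)C=C)[C@@]1(OC(C)=O)C[C@@H](C)[C@H](O[C@@H](C)c2c(C(C)C)cc(C(C)C)cc2C(C)C)[C@@H]1/C=C(\C)CO[Si](C)(C)C(C)(C)C | intermediate
33 | 1-bromo-3-methylbut-2-ene | CC(C)=CCBr | starting material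
34 | acetaldehyde | CC=O | starting material
35 | 3,3-dimethylpent-4-en-2-ol (racemic) | CC(O)C(C)(C)C=C | intermediate
36 | 3,3-dimethylpent-4-en-2-one | CC(=O)C(C)(C)C=C | intermediate
37 | C1,C1'-diacetate with the complete (E)-side chain, auxiliary ether at C4, silyl ether on the C5 arm | CC(=O)O[C@H]([C@H](C)/C=C/C(C)(C)C(C)=O)[C@@]1(OC(C)=O)C[C@@H](C)[C@H](O[C@@H](C)c2c(C(C)C)cc(C(C)C)cc2C(C)C)[C@@H]1/C=C(\C)CO[Si](C)(C)C(C)(C)C | intermediate
38 | C1,C1'-diacetate with free C4 hydroxyl and (E)-3-hydroxy-2-methylprop-1-enyl arm | CC(=O)O[C@H]([C@H](C)/C=C/C(C)(C)C(C)=O)[C@@]1(OC(C)=O)C[C@@H](C)[C@H](O)[C@@H]1/C=C(\C)CO | intermediate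
39 | C1,C1'-diacetate with free C4 hydroxyl and (E)-2-methyl-3-oxoprop-1-enyl arm | CC(=O)O[C@H]([C@H](C)/C=C/C(C)(C)C(C)=O)[C@@]1(OC(C)=O)C[C@@H](C)[C@H](O)[C@@H]1/C=C(\C)C=O | intermediate
40 | CNP0489076.2 (C1 R, C3 R, C4 S, C5 S, C1' R, C2' R) | CC(=O)O[C@H]([C@H](C)/C=C/C(C)(C)C(C)=O)[C@@]1(OC(C)=O)C[C@@H](C)[C@H](OC(=O)c2ccccc2)[C@@H]1/C=C(\C)C=O | target

Total step count: 18.
Longest linear sequence: 15 steps (steps 1, 2, 3, 5–12, 15–18, from alcohol 1); steps 4 and 13–14 are side branches.

Steps most likely to fail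

Step 15. The ruthenium alkylidene may engage the vinyl group on the quaternary carbon of 36 too slowly, so that catalyst decay, double-bond migration and self-metathesis of 32 outrun productive cross-metathesis. The fallback sets out from 32 and returns at 37. Chemoselective hydroboration of the terminal vinyl group with 9-BBN and oxidation with NaBO3 would give the primary alcohol F1, and Dess–Martin oxidation the aldehyde F2. A Mukaiyama aldol addition of 3-methyl-2-(trimethylsilyloxy)but-2-ene (BF3·OEt2, CH2Cl2, −78 °C) would then attach the gem-dimethyl ketone as the β-hydroxy ketone F3 (carbinol epimers). Dehydration with the Burgess reagent, possible only toward C3' because C5' is quaternary, should give the (E)-alkene 37.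

Step 8. Acid-promoted loss of water from the aldol to a cross-conjugated dienone, or epimerization at C5 of the β,γ-unsaturated ketone during isomerization and silylation, may erode the material. The fallback sets out from 18 and returns at 21, and step 7 is then omitted. The same rhenium-catalysed transposition is run one step earlier on the chloro aldol 18, whose C5 carries no hydrogen, to give the primary allylic alcohol F4, which is silylated (TBSCl, imidazole) to the silyl ether F5. Reductive dechlorination with SmI2 in THF/MeOH at −78 °C would then form the samarium dienolate, whose kinetic α-protonation on the face opposite the C4 ether should give 21.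

Step 6. The chloro-enolate may lose the C4 alkoxide by β-elimination, the chloro aldolate may revert or close to an epoxide (Darzens) before the quench, and residual cuprate may add in conjugate fashion to methacrolein. The fallback sets out from 15 and returns at 18. Reductive silylation (Zn, Me3SiCl, Et2O) would give the isolable 2-chloro silyl enol ether F6, and a Mukaiyama aldol addition to methacrolein (BF3·OEt2, CH2Cl2, −78 °C) would give 18 without a free metal enolate being present.

Further compounds
F1 | step 15 | primary alcohol from hydroboration of 32 (C4' hydroxyl) | CC(=O)O[C@H]([C@H](C)CCO)[C@@]1(OC(C)=O)C[C@@H](C)[C@H](O[C@@H](C)c2c(C(C)C)cc(C(C)C)cc2C(C)C)[C@@H]1/C=C(\C)CO[Si](C)(C)C(C)(C)C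
F2 | step 15 | C4' aldehyde | CC(=O)O[C@H]([C@H](C)CC=O)[C@@]1(OC(C)=O)C[C@@H](C)[C@H](O[C@@H](C)c2c(C(C)C)cc(C(C)C)cc2C(C)C)[C@@H]1/C=C(\C)CO[Si](C)(C)C(C)(C)C
F3 | step 15 | β-hydroxy ketone from the Mukaiyama aldol (C4' carbinol epimers) | CC(=O)O[C@H]([C@H](C)CC(O)C(C)(C)C(C)=O)[C@@]1(OC(C)=O)C[C@@H](C)[C@H](O[C@@H](C)c2c(C(C)C)cc(C(C)C)cc2C(C)C)[C@@H]1/C=C(\C)CO[Si](C)(C)C(C)(C)C
F4 | step 8 | (3S,4R)-2-chloro-2-[(E)-3-hydroxy-2-methylprop-1-en-1-yl]-4-methyl-3-[(1S)-1-(2,4,6-triisopropylphenyl)ethoxy]cyclopentan-1-one | O=C1C[C@@H](C)[C@H](O[C@@H](C)c2c(C(C)C)cc(C(C)C)cc2C(C)C)C1(Cl)/C=C(\C)CO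
F5 | step 8 | tert-butyldimethylsilyl ether of F4 | O=C1C[C@@H](C)[C@H](O[C@@H](C)c2c(C(C)C)cc(C(C)C)cc2C(C)C)C1(Cl)/C=C(\C)CO[Si](C)(C)C(C)(C)C
F6 | step 6 | (3S,4R)-2-chloro-4-methyl-3-[(1S)-1-(2,4,6-triisopropylphenyl)ethoxy]-1-(trimethylsilyloxy)cyclopent-1-ene | C[Si](C)(C)OC1=C(Cl)[C@@H](O[C@@H](C)c2c(C(C)C)cc(C(C)C)cc2C(C)C)[C@H](C)C1
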